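## Structural features

The target is a flavonol: a benzene ring A fused to a γ-pyranone ring C (a 4H-chromen-4-one), with the 3-methoxy-4-oxygenated phenyl ring B attached to C2 through the C2–C1' bond. Three oxygens are hydrogen sulfate esters: O7 on ring A, O4' on ring B, and the enolic O3 on ring C, which sits between the C4 carbonyl and ring B. C5 is unsubstituted and the 3'-oxygen is a methyl ether. There is no stereocentre, so nothing has to be set or guarded stereochemically. The fragile groups are the three sulfate monoesters, which are strong acids, hydrolyse in acidic medium (most easily at O3) and make the molecule very polar. In the unsulfated core the C2=C3 enol-ether bond is opened by hard nucleophiles at C2. The real difficulties are the 7-mono-oxygenated, 5-unsubstituted ring A (no symmetric precursor places the oxygen), the oxygen at C3, and the exhaustive sulfation with isolation of a triply acidic product. The key step uses the fact that C4a and C8a are neighbours on ring A and carry the C4 carbonyl carbon and O1, which together are the C(=O)–O unit of a carboxylic acid. An aryne with its triple bond between these two carbons can take up both from an arylpropiolic acid, whose alkyne then supplies C3, C2 and ring B.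

## Logic of the disconnections

18 ⇒ 16. The three O–S bonds at O3, O7 and O4' are cut first, because the sulfates are the most labile and most polar groups and would survive none of the other operations. This leaves the neutral triol 16 and one final, non-selective operation. The forward step must sulfate every hydroxyl, including the hydrogen-bonded enolic one at C3, and must release the acid from salt 17 without hydrolysis.

16 ⇒ 15. In the retrosynthetic sense two O-benzyl groups and a bromine at C5 are added. The benzyl ethers mask the phenols through organolithium, fluoride and oxidation chemistry, and the bromine is the regiochemical control element of the key step. All three are chosen so that one hydrogenolysis removes them, which costs no extra step. The forward step must cleave two C–O bonds and one C–Br bond without reducing the pyranone.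

15 ⇒ 13 (through 14). The C3–O bond is cut. The key step cannot deliver this oxygen, because C3 originates as an alkyne carbon that ends up bearing hydrogen. The forward step must oxidise the electron-poor C2=C3 bond without opening ring C and without attacking the benzyl ethers. A neutral oxygen-transfer reagent followed by acid-induced rearrangement of 14 meets this demand.

13 ⇒ 5 + 10 (through 11 and 12). The bonds C8a–O1, C4a–C4 and O1–C2 are cut, which removes ring C and divides the molecule into two halves of similar size. Ring A becomes aryne equivalent 5, and the carboxyl carbon, the two alkyne carbons and ring B become 10. The forward step must add the carboxylate oxygen to the correct aryne terminus (controlled by the bromine next to the triple bond), transfer the acyl group to the neighbouring carbon, and close ring C in the 6-endo mode.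

5 ⇒ 2 ⇒ 1 (through 3 and 4). The O–S bond of the triflate and the C–Si bond are cut, then both C–Br bonds. The silyl group is traced back to an O-silyl group that migrates to carbon after bromine–lithium exchange, so the two ortho positions of 1 are differentiated only after a symmetric dibromination. The forward steps need clean dibromination ortho to the hydroxyl and a single bromine–lithium exchange.

10 ⇒ 8 ⇒ 7 ⇒ 6 (through 9). The C(sp)–CO2H bond is cut, then the alkyne is taken back to an aldehyde by one-carbon homologation, then the O-benzyl bond is cut. This reaches an inexpensive aromatic aldehyde that already has the ring B oxygen pattern. The forward steps need an acetylide that tolerates the benzyl ether and is trapped by carbon dioxide.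

## Other disconnections considered

Alternative 1: The cut is the single bond O1–C8a. In the forward direction the potassium enolate of 2-(benzyloxy)-1-[4-(benzyloxy)-2-fluorophenyl]-3-[4-(benzyloxy)-3-methoxyphenyl]propane-1,3-dione A1 (K2CO3, warm DMF) would displace fluoride from ring A through the oxygen of the ring B carbonyl. This intramolecular SNAr closure would give the fully benzylated flavonol A2.
- In its favour: the C3 oxygen is carried from the start, so no late oxidation and no peroxide are needed. The position of fluorine fixes the ring A regiochemistry absolutely. One hydrogenolysis of A2 leads directly to 16.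
- Against it here: the key step forms one bond only, so the C4–C3–C2 chain with its oxygenated central carbon must be built beforehand by a crossed Claisen-type acylation of an α-benzyloxy ketone. That step is open to O-acylation and retro-Claisen cleavage. The fluorine is activated by a single ortho carbonyl whose pull is weakened by the para benzyloxy group, and the fluorinated ring A building block is less accessible than 1.
- Comparison: on structure the alternative is better at C3 and at C5, since no oxidation and no directing atom are needed, and its endgame is one step shorter. On mechanism its closure is the more predictable of the two. On step economy the gain at the end would probably be spent in making A1, so the totals are expected to be about equal. The chosen plan is the more convergent, since its key step joins two halves and forms three bonds.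

Alternative 2: The cuts are C4–C4a and O1–C2, with ring A traced back to non-aromatic cyclohexane-1,3-dione A3. Forward, the benzyl enol ether 3-(benzyloxy)cyclohex-2-en-1-one A4 would be deprotonated by LDA at the α' carbon. The cross-conjugated lithium enolate would be C-acylated by 3-[4-(benzyloxy)-3-methoxyphenyl]prop-2-ynoyl chloride A5 (from 10), and the enol oxygen would then add to the ynone to give dihydrochromenone A6.
- In its favour: the ring A source is very cheap. The 7-oxygen is inherent in the dione, so there is no regiochemical question and no bromine. It uses the same acid 10.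
- Against it here: A6 is two hydrogens short of an aromatic ring A. The dehydrogenation across C5–C6 (for example with DDQ) must spare two benzyl ethers and an acid-sensitive benzyl enol ether. The acylation must favour carbon over oxygen and must avoid conjugate addition to the ynoyl chloride, and A5 is a sensitive reagent. C3 would still lack its oxygen.
- Comparison: on regiocontrol the alternative is the better, being unambiguous without a directing atom. On mechanism it relies on a less predictable enolate acylation. On step economy it is worse, because aromatisation is added to the same C3 oxidation, deprotection and sulfation.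

Alternative 3: The cuts are C4a–C4, C4–C3 and O1–C2, with C4 traced to carbon monoxide. Forward, 5-(benzyloxy)-2-iodophenol A7, carbon monoxide A8 and 1-(benzyloxy)-4-ethynyl-2-methoxybenzene A9 would combine under PdCl2(PPh3)2 in Et2NH. Oxidative addition of zerovalent palladium into the C–I bond, CO insertion and alkynylation would give an ortho-hydroxyaryl ynone, which the amine would close through an enaminone to flavone A10.
- In its favour: it forms three bonds and ring C in one catalytic operation, equal to the chosen step in bond count. The ring A regiochemistry is fixed by the iodine and no bromine has to be removed. A9 needs no carboxylation (it would come from 8). This type of carbonylative annulation has broad precedent.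
- Against it here: pressurised, toxic CO runs against the aim of a safe route. A7 requires a regioselective iodination of a resorcinol monoether, so the regiochemical problem is moved and not removed. Closure in the 5-exo mode is a known competitor. A10 lacks the C3 oxygen exactly as 13 does, so the endgame is the same.
- Comparison: on precedent and atom economy the alternative is the better (no silyl triflate, no directing halogen). On step count the two are equal to within one step. The chosen plan is better on operational hazard (no CO gas, no transition metal in the ring-forming step) and takes its regiochemistry from a symmetric dibromination of 1.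

Key step: step 6

Assumption on the chemistry: the target is taken as the free tris(hydrogen sulfate) as drawn. Because aryl hydrogen sulfates hydrolyse autocatalytically, it is formed as salt 17 and converted to the acid only at the very end, in the cold; for storage it would be kept as a salt.

Check of the key-step atom mapping: in 5 the triflate carbon lies between C–Br and C–SiMe3. The aryne carbons therefore become C4a (next to C–Br, the future C5) and C8a, and the benzyloxy group para to the triflate ends at C7. Precursor and product are consistent and need no correction. Bromine and benzyl are kept as spectator groups because one hydrogenolysis removes all of them.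

## Steps

Step 1
Reactants: 1 4-(benzyloxy)phenol
Product: 2 4-(benzyloxy)-2,6-dibromophenol
Conditions: NBS (2.05 equiv), i-Pr2NH (0.2 equiv), CH2Cl2, 0 °C → rt
Reagents that add atoms: N-bromosuccinimide, O=C1CCC(=O)N1Br
Why: Amine-mediated ortho-bromination of a phenol (electrophilic aromatic substitution); the N-bromoamine formed from NBS and i-Pr2NH is delivered by hydrogen bonding to the two positions flanking the hydroxyl, the para position being blocked, and solid NBS avoids liquid bromine.

Step 2
Reactants: 2 4-(benzyloxy)-2,6-dibromophenol
Product: 5 4-(benzyloxy)-2-bromo-6-(trimethylsilyl)phenyl trifluoromethanesulfonate, via aryl trimethylsilyl ether 3 (not isolated), via lithium 2-silylphenoxide 4 (not isolated)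
Conditions: HMDS, THF, reflux, then evaporate; n-BuLi (1.05 equiv), THF, −78 °C; Tf2O (1.2 equiv), −78 °C → rt
Reagents that add atoms: hexamethyldisilazane, C[Si](C)(C)N[Si](C)(C)C; trifluoromethanesulfonic anhydride, O=S(=O)(OS(=O)(=O)C(F)(F)F)C(F)(F)F
Why: HMDS silylates the hindered phenol with ammonia as the only by-product; one equivalent of n-BuLi exchanges one of the two equivalent bromines, the ortho-lithiated silyl ether undergoes a fast 1,3 O-to-C silyl shift (retro-Brook rearrangement), and phenoxide 4 is trapped by Tf2O. This is the standard entry to 2-bromo-6-silylaryl triflates, run in one flask at low temperature.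

Step 3
Reactants: 6 vanillin
Product: 7 4-(benzyloxy)-3-methoxybenzaldehyde
Conditions: BnBr (1.1 equiv), K2CO3, MeCN, 60 °C
Reagents that add atoms: benzyl bromide, BrCc1ccccc1
Why: Williamson ether synthesis on the acidic phenol; the benzyl ether tolerates the organolithium, fluoride and dioxirane steps and is removed together with the bromine in step 8.

Step 4
Reactants: 7 4-(benzyloxy)-3-methoxybenzaldehyde
Product: 8 1-(benzyloxy)-4-(2,2-dibromoethenyl)-2-methoxybenzene
Conditions: CBr4 (1.5 equiv), PPh3 (3 equiv), CH2Cl2, 0 °C
Reagents that add atoms: carbon tetrabromide, BrC(Br)(Br)Br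
Why: Ramirez dibromo-olefination, the first stage of the Corey–Fuchs sequence; the ylide formed from PPh3 and CBr4 undergoes a Wittig reaction with the aldehyde.

Step 5
Reactants: 8 1-(benzyloxy)-4-(2,2-dibromoethenyl)-2-methoxybenzene
Product: 10 3-[4-(benzyloxy)-3-methoxyphenyl]prop-2-ynoic acid, via lithium arylacetylide 9 (not isolated)
Conditions: n-BuLi (2.2 equiv), THF, −78 °C → 0 °C; CO2 (g), −78 °C → rt; 1 M HCl
Reagents that add atoms: carbon dioxide, O=C=O
Why: Second stage of the Corey–Fuchs sequence; bromine–lithium exchange and Fritsch–Buttenberg–Wiechell rearrangement give the alkyne, the second equivalent of n-BuLi gives acetylide 9, and carboxylation followed by acidification gives the propiolic acid in the same flask.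

Step 6
Reactants: 5 4-(benzyloxy)-2-bromo-6-(trimethylsilyl)phenyl trifluoromethanesulfonate; 10 3-[4-(benzyloxy)-3-methoxyphenyl]prop-2-ynoic acid
Product: 13 7-(benzyloxy)-2-[4-(benzyloxy)-3-methoxyphenyl]-5-bromo-4H-chromen-4-one, via aryne 11 (not isolated), via cesium ynone phenoxide 12 (not isolated)
Conditions: 5 (1.5 equiv), CsF (4 equiv), THF, 125 °C, sealed pressure tube
Reagents that add atoms: none
Why: Fluoride attacks the silicon of 5 and the resulting aryl anion expels triflate, releasing 5-(benzyloxy)-3-bromobenzyne 11 slowly in the presence of the cesium carboxylate of 10. The carboxylate oxygen adds to the aryne carbon remote from bromine (future C8a), because the C–Br bond inductively stabilises negative charge on the neighbouring carbon (future C4a) and distorts the triple bond so that the remote terminus is the more electrophilic; the more distant benzyloxy group has only a weak, opposing influence. The aryl anion then attacks the carbonyl carbon of the ester just formed (four-membered alkoxide), and ring opening gives ortho-acyl phenoxide 12, a net insertion of the aryne into the acid C–O bond that forms C8a–O1 and C4a–C4. The phenoxide adds to the β-carbon of the ynone in a 6-endo-dig oxa-Michael closure, forming O1–C2 and ring C, and protonation of the allenolate gives 13. The closest known reaction type is this same fluoride-induced aryne insertion into carboxylic acids, which turns arylpropiolic acids into flavones, so the step applies known chemistry to a new pair of partners. No stereocentre is created. Three selectivities are needed: the regiochemistry of addition (secured by the bromine, removed in step 8); acyl transfer in preference to protonation or bromide loss of the aryl anion (favoured by the aprotic medium and the high temperature, with the excess of 5 compensating for aryne lost to side reactions); and 6-endo over 5-exo closure (secured by the polarisation of the ynone, whose β-carbon is the Michael position and whose allenolate is stabilised by the C4 carbonyl).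

Step 7
Reactants: 13 7-(benzyloxy)-2-[4-(benzyloxy)-3-methoxyphenyl]-5-bromo-4H-chromen-4-one
Product: 15 7-(benzyloxy)-2-[4-(benzyloxy)-3-methoxyphenyl]-5-bromo-3-hydroxy-4H-chromen-4-one, via flavone 2,3-epoxide 14 (not isolated)
Conditions: DMDO (ca. 0.08 M in acetone, 3 equiv), CH2Cl2, 0 °C → rt; Me2S; then p-TsOH·H2O (cat.), CH2Cl2, rt
Reagents that add atoms: dimethyldioxirane, CC1(C)OO1
Why: Dioxirane epoxidation of the C2=C3 enol-ether bond of a flavone is a concerted, neutral oxygen transfer, so the base-sensitive pyranone is not opened; acid then opens epoxide 14 at C2 to the O1- and aryl-stabilised cation and loss of H3 gives the 3-hydroxyflavone. The two stereocentres of 14 (cis by ring fusion, racemic) disappear in this rearrangement; the oxidant is used only as a dilute solution and its excess is destroyed with Me2S before concentration.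

Step 8
Reactants: 15 7-(benzyloxy)-2-[4-(benzyloxy)-3-methoxyphenyl]-5-bromo-3-hydroxy-4H-chromen-4-one
Product: 16 3,7-dihydroxy-2-(4-hydroxy-3-methoxyphenyl)-4H-chromen-4-one
Conditions: H2 (1 atm), 10% Pd/C (water-wet), Et3N (1.5 equiv), THF/MeOH, rt
Reagents that add atoms: none
Why: Palladium-catalysed hydrogenolysis cleaves both benzylic C–O bonds and, with Et3N as HBr scavenger, the C5–Br bond activated by the ortho carbonyl; the C2=C3 bond of the chromone is part of a vinylogous ester and should not be reduced under these mild conditions.

Step 9
Reactants: 16 3,7-dihydroxy-2-(4-hydroxy-3-methoxyphenyl)-4H-chromen-4-one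
Product: 18 2-(3-methoxy-4-sulfooxyphenyl)-4-oxo-4H-chromene-3,7-diyl bis(hydrogen sulfate), via tris(triethylammonium) salt 17 (not isolated)
Conditions: SO3·NEt3 (8 equiv per OH), DMA, 65 °C; then Dowex 50WX8 (H+ form), H2O, 0–5 °C, freeze-drying
Reagents that add atoms: sulfur trioxide–triethylamine complex, CC[N+](CC)(CC)S(=O)(=O)[O-]
Why: O-sulfation of phenols and of the enolic 3-OH with an amine–sulfur trioxide complex; a large excess and warming drive the hydrogen-bonded 3-OH to completion, and since every hydroxyl is meant to react no selectivity is required. Cold cation exchange converts salt 17 into the tris(hydrogen sulfate).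

## Compound list

1 | 4-(benzyloxy)phenol | Oc1ccc(OCc2ccccc2)cc1 | starting material
2 | 4-(benzyloxy)-2,6-dibromophenol | Oc1c(Br)cc(OCc2ccccc2)cc1Br | intermediate
3 | [4-(benzyloxy)-2,6-dibromophenoxy]trimethylsilane | C[Si](C)(C)Oc1c(Br)cc(OCc2ccccc2)cc1Br | intermediate (not isolated)
4 | lithium 4-(benzyloxy)-2-bromo-6-(trimethylsilyl)phenoxide | [Li+].[O-]c1c(Br)cc(OCc2ccccc2)cc1[Si](C)(C)C | intermediate (not isolated)
5 | 4-(benzyloxy)-2-bromo-6-(trimethylsilyl)phenyl trifluoromethanesulfonate | C[Si](C)(C)c1cc(OCc2ccccc2)cc(Br)c1OS(=O)(=O)C(F)(F)F | intermediate
6 | vanillin (4-hydroxy-3-methoxybenzaldehyde) | COc1cc(C=O)ccc1O | starting material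
7 | 4-(benzyloxy)-3-methoxybenzaldehyde | COc1cc(C=O)ccc1OCc1ccccc1 | intermediate
8 | 1-(benzyloxy)-4-(2,2-dibromoethenyl)-2-methoxybenzene | COc1cc(C=C(Br)Br)ccc1OCc1ccccc1 | intermediate
9 | lithium [4-(benzyloxy)-3-methoxyphenyl]ethynide | [Li+].[C-]#Cc1ccc(OCc2ccccc2)c(OC)c1 | intermediate (not isolated)
10 | 3-[4-(benzyloxy)-3-methoxyphenyl]prop-2-ynoic acid | COc1cc(C#CC(=O)O)ccc1OCc1ccccc1 | intermediate
11 | 5-(benzyloxy)-3-bromobenzyne | BrC1=CC(OCc2ccccc2)=CC#C1 | intermediate (not isolated)
12 | cesium 5-(benzyloxy)-2-{3-[4-(benzyloxy)-3-methoxyphenyl]prop-2-ynoyl}-3-bromophenoxide | [Cs+].[O-]c1cc(OCc2ccccc2)cc(Br)c1C(=O)C#Cc1ccc(OCc2ccccc2)c(OC)c1 | intermediate (not isolated)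
13 | 7-(benzyloxy)-2-[4-(benzyloxy)-3-methoxyphenyl]-5-bromo-4H-chromen-4-one | COc1cc(-c2cc(=O)c3c(Br)cc(OCc4ccccc4)cc3o2)ccc1OCc1ccccc1 | intermediate
14 | 7-(benzyloxy)-2-[4-(benzyloxy)-3-methoxyphenyl]-5-bromo-2,3-epoxy-2,3-dihydro-4H-chromen-4-one (cis-fused, racemic; one enantiomer written) | COc1cc([C@]23Oc4cc(OCc5ccccc5)cc(Br)c4C(=O)[C@H]2O3)ccc1OCc1ccccc1 | intermediate (not isolated)
15 | 7-(benzyloxy)-2-[4-(benzyloxy)-3-methoxyphenyl]-5-bromo-3-hydroxy-4H-chromen-4-one | COc1cc(-c2oc3cc(OCc4ccccc4)cc(Br)c3c(=O)c2O)ccc1OCc1ccccc1 | intermediate
16 | 3,7-dihydroxy-2-(4-hydroxy-3-methoxyphenyl)-4H-chromen-4-one | COc1cc(-c2oc3cc(O)ccc3c(=O)c2O)ccc1O | intermediate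
17 | tris(triethylammonium) 2-(3-methoxy-4-sulfonatooxyphenyl)-4-oxo-4H-chromene-3,7-diyl disulfate | COc1cc(-c2oc3cc(OS(=O)(=O)[O-])ccc3c(=O)c2OS(=O)(=O)[O-])ccc1OS(=O)(=O)[O-].CC[NH+](CC)CC.CC[NH+](CC)CC.CC[NH+](CC)CC | intermediate (not isolated)
18 | 2-(3-methoxy-4-sulfooxyphenyl)-4-oxo-4H-chromene-3,7-diyl bis(hydrogen sulfate) | COc1cc(-c2oc3cc(OS(=O)(=O)O)ccc3c(=O)c2OS(=O)(=O)O)ccc1OS(=O)(=O)O | target

## Step count and risk assessment

Total step count: 9. Longest linear sequence: 7 steps (steps 3, 4, 5, 6, 7, 8, 9, from 6). The ring A branch (steps 1 and 2) joins at step 6. Compound 7 is itself a catalogue compound; buying it would remove step 3.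

Least certain steps:

**Step 6 (key step).** The aryl anion formed next to bromine may be protonated before it transfers the acyl group, so that the reaction stops at O-arylation. It may also lose bromide and generate a second aryne. Acid 10 may decarboxylate at 125 °C, and the remote benzyloxy group may erode the regiochemical bias. The fallback gives up the aryne and builds the flavonol by chalcone oxidation, setting out from 7 and returning at 16:
- Claisen–Schmidt condensation of 7 with commercially available 1-[4-(benzyloxy)-2-hydroxyphenyl]ethan-1-one F1 (KOH, EtOH, rt) would give (E)-1-[4-(benzyloxy)-2-hydroxyphenyl]-3-[4-(benzyloxy)-3-methoxyphenyl]prop-2-en-1-one F2.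
- Algar–Flynn–Oyamada oxidation (30% H2O2, NaOH, MeOH/THF, 0 °C → rt) would close ring C with the C3 oxygen in place, giving 7-(benzyloxy)-2-[4-(benzyloxy)-3-methoxyphenyl]-3-hydroxy-4H-chromen-4-one F3.
- Hydrogenolysis under the conditions of step 8 (no base needed) would then give 16.

**Step 7.** Epoxidation of the electron-poor C2=C3 bond is slow, so oxidation of the benzylic C–H bonds of the ethers or of the electron-rich ring B may compete, and the rearrangement of the epoxide may be incomplete. The fallback sets out from 13 and returns at 15 without any peroxide:
- Oxidation with PhI(OAc)2 and KOH in MeOH (0 °C → rt) would add methoxide at C2 and oxidise the resulting enolate at C3 with trivalent iodine. This would give 7-(benzyloxy)-2-[4-(benzyloxy)-3-methoxyphenyl]-5-bromo-2,4,4-trimethoxy-3,4-dihydro-2H-chromen-3-ol F4.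
- Aqueous HCl in acetone would hydrolyse the acetal and eliminate methanol to give 15.

**Step 8.** Cleavage of the C–Br bond may stall through poisoning of the catalyst by bromide, or prolonged exposure may lead to saturation of the C2=C3 bond. The fallback separates the two tasks and avoids hydrogen gas, setting out from 15 and returning at 16:
- BCl3 with pentamethylbenzene in CH2Cl2 at −78 °C would remove both benzyl groups without touching the methyl ether, giving 5-bromo-3,7-dihydroxy-2-(4-hydroxy-3-methoxyphenyl)-4H-chromen-4-one F5.
- Homogeneous transfer hydrodehalogenation (Pd(OAc)2, PPh3, HCO2H, Et3N, DMF, 80 °C) would then give 16.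

**Step 9.** Sulfation of the hindered, hydrogen-bonded 3-OH may remain incomplete, and hydrolysis may occur while the acid form is generated and dried. The fallback introduces the sulfates in protected, neutral form, setting out from 16 and returning at 18:
- 2,2,2-Trichloroethyl chlorosulfate with Et3N and DMAP in THF would give 2-methoxy-4-{4-oxo-3,7-bis[(2,2,2-trichloroethoxy)sulfonyloxy]-4H-chromen-2-yl}phenyl 2,2,2-trichloroethyl sulfate F6, which can be purified on silica.
- Zn dust and HCO2NH4 in MeOH would unmask it to the triammonium salt of 18 F7.
- The same cold cation exchange as in step 9 would give 18.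

## Further compounds

F1 | step 6 | 1-[4-(benzyloxy)-2-hydroxyphenyl]ethan-1-one | CC(=O)c1ccc(OCc2ccccc2)cc1O
F2 | step 6 | (E)-1-[4-(benzyloxy)-2-hydroxyphenyl]-3-[4-(benzyloxy)-3-methoxyphenyl]prop-2-en-1-one | COc1cc(/C=C/C(=O)c2ccc(OCc3ccccc3)cc2O)ccc1OCc1ccccc1
F3 | step 6 | 7-(benzyloxy)-2-[4-(benzyloxy)-3-methoxyphenyl]-3-hydroxy-4H-chromen-4-one | COc1cc(-c2oc3cc(OCc4ccccc4)ccc3c(=O)c2O)ccc1OCc1ccccc1
F4 | step 7 | 7-(benzyloxy)-2-[4-(benzyloxy)-3-methoxyphenyl]-5-bromo-2,4,4-trimethoxy-3,4-dihydro-2H-chromen-3-ol (racemic; configuration at C2 and C3 not defined, both centres are lost in the next operation) | COc1cc(C2(OC)Oc3cc(OCc4ccccc4)cc(Br)c3C(OC)(OC)C2O)ccc1OCc1ccccc1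
F5 | step 8 | 5-bromo-3,7-dihydroxy-2-(4-hydroxy-3-methoxyphenyl)-4H-chromen-4-one | COc1cc(-c2oc3cc(O)cc(Br)c3c(=O)c2O)ccc1O
F6 | step 9 | 2-methoxy-4-{4-oxo-3,7-bis[(2,2,2-trichloroethoxy)sulfonyloxy]-4H-chromen-2-yl}phenyl 2,2,2-trichloroethyl sulfate | COc1cc(-c2oc3cc(OS(=O)(=O)OCC(Cl)(Cl)Cl)ccc3c(=O)c2OS(=O)(=O)OCC(Cl)(Cl)Cl)ccc1OS(=O)(=O)OCC(Cl)(Cl)Cl
F7 | step 9 | triammonium 2-(3-methoxy-4-sulfonatooxyphenyl)-4-oxo-4H-chromene-3,7-diyl disulfate | COc1cc(-c2oc3cc(OS(=O)(=O)[O-])ccc3c(=O)c2OS(=O)(=O)[O-])ccc1OS(=O)(=O)[O-].[NH4+].[NH4+].[NH4+]
A1 | alternative 1 | 2-(benzyloxy)-1-[4-(benzyloxy)-2-fluorophenyl]-3-[4-(benzyloxy)-3-methoxyphenyl]propane-1,3-dione (racemic, enolisable) | COc1cc(C(=O)C(OCc2ccccc2)C(=O)c2ccc(OCc3ccccc3)cc2F)ccc1OCc1ccccc1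
A2 | alternative 1 | 3,7-bis(benzyloxy)-2-[4-(benzyloxy)-3-methoxyphenyl]-4H-chromen-4-one | COc1cc(-c2oc3cc(OCc4ccccc4)ccc3c(=O)c2OCc2ccccc2)ccc1OCc1ccccc1
A3 | alternative 2 | cyclohexane-1,3-dione | O=C1CCCC(=O)C1
A4 | alternative 2 | 3-(benzyloxy)cyclohex-2-en-1-one | O=C1C=C(OCc2ccccc2)CCC1
A5 | alternative 2 | 3-[4-(benzyloxy)-3-methoxyphenyl]prop-2-ynoyl chloride | COc1cc(C#CC(=O)Cl)ccc1OCc1ccccc1
A6 | alternative 2 | 7-(benzyloxy)-2-[4-(benzyloxy)-3-methoxyphenyl]-5,6-dihydro-4H-chromen-4-one | COc1cc(C2=CC(=O)C3=C(C=C(OCc4ccccc4)CC3)O2)ccc1OCc1ccccc1
A7 | alternative 3 | 5-(benzyloxy)-2-iodophenol | Oc1cc(OCc2ccccc2)ccc1I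
A8 | alternative 3 | carbon monoxide | [C-]#[O+]
A9 | alternative 3 | 1-(benzyloxy)-4-ethynyl-2-methoxybenzene | COc1cc(C#C)ccc1OCc1ccccc1
A10 | alternative 3 | 7-(benzyloxy)-2-[4-(benzyloxy)-3-methoxyphenyl]-4H-chromen-4-one | COc1cc(-c2cc(=O)c3ccc(OCc4ccccc4)cc3o2)ccc1OCc1ccccc1
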